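The target is an unbranched, even-numbered C20 acyl chain whose C1 carbonyl bears a benzyloxy group. Its only ring, the phenyl, is a spectator. Everything rests on cutting C2–C3, which divides the chain into a C18 acyl donor (C3–C20) and a two-carbon malonyl nucleophile (C1–C2) that already carries the benzyl ester. In one operation the magnesium-chelated half-ester enolate is acylated at carbon and loses CO2, delivering the whole C20 skeleton as its 3-oxo ester. The precursor is 1-stearoylimidazole: a linear C17 alkyl group on an N-acylimidazole carbonyl. The surplus C3 oxygen is then removed by reduction, elimination and conjugate reduction without touching the benzylic C–O bond.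

Key step: step 2

Remark on the chemistry: the target has no stereocentre and no stereogenic double bond, so it is achiral and exists in one form only; the racemic C3 carbinol and the E-alkene met on the way are both erased before the end.

Step 1
Reactants: 1 stearic acid (octadecanoic acid); 2 1,1'-carbonyldiimidazole
Product: 3 1-stearoylimidazole (1-(1H-imidazol-1-yl)octadecan-1-one)
Conditions: 2 (1.0 equiv), THF, 40 °C until gas evolution ends, N2 sparge; evaporate, crude solid (with its imidazole) used as such under N2
Reagents that add atoms: 1,1'-carbonyldiimidazole (compound 2), O=C(n1ccnc1)n1ccnc1
Why: Carboxylic acid activation with CDI (N-acylimidazole formation) is driven to completion by loss of CO2, and exactly one equivalent of 2 is used so that none survives into step 2.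

Step 2
Reactants: 3 1-stearoylimidazole; 4 monobenzyl malonate (3-(benzyloxy)-3-oxopropanoic acid)
Product: 7 benzyl 3-oxoicosanoate, via magnesium malonate enolate 5 (not isolated), via acylmalonate half-ester 6 (not isolated)
Conditions: 4 (1.4 equiv), anhydrous MgCl2 (1.5 equiv), Et3N (3 equiv), THF, rt, 2 h; then 3 in THF, rt → 45 °C; 1 M HCl, 0 °C
Reagents that add atoms: magnesium chloride, [Mg+2].[Cl-].[Cl-] (its magnesium is present only in the unisolated 5 and in the salt form of 6; 7 keeps no reagent atoms)
Why: Magnesium binds both carbonyl oxygens of 4, which acidifies the C2–H enough for Et3N to generate the chelated enolate-carboxylate 5; its C2 adds to the acyl carbonyl of 3 (the future C3) and imidazole is expelled, giving the acylmalonate 6. As a β-keto carboxylate, 6 loses CO2 at or slightly above room temperature and ends as the magnesium chelate of the enolate of 7, so the C2–C3 bond formation cannot revert; the acid quench releases 7. The closest known reaction type is this very one, the decarboxylative Claisen condensation of magnesium malonate half-ester salts with N-acylimidazoles, an established entry to β-keto esters including benzyl-type esters. No ring is closed and no stereocentre is created (C2 of 6 is configurationally labile and becomes a CH2). Two selectivities are needed: C- over O-acylation, secured because both enolate oxygens are tied up in the chelate and any O-acyl species is itself an acyl donor that returns to the pool, and single over double acylation, secured because after CO2 loss the product rests as a chelated enolate that is inert towards so mild an acyl donor. Generating 5 with MgCl2/Et3N instead of a magnesium alkoxide keeps every foreign alkoxide out of the flask, so the benzyl ester cannot exchange, and the absence of residual CDI means nothing else consumes 5.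

Step 3
Reactants: 7 benzyl 3-oxoicosanoate
Product: 8 benzyl (±)-3-hydroxyicosanoate
Conditions: NaBH4 (0.5 equiv), THF/i-PrOH 4:1, 0 °C; aq NH4Cl
Reagents that add atoms: none
Why: Chemoselective borohydride 1,2-reduction of a ketone beside an ester should give the β-hydroxy ester, with the limited hydride charge, low temperature and hindered alcohol co-solvent guarding against diol formation and ester exchange, and the new C3 stereocentre is deliberately left racemic because step 4 destroys it.

Step 4
Reactants: 8 benzyl (±)-3-hydroxyicosanoate
Product: 10 benzyl (E)-icos-2-enoate, via C3 mesylate 9 (not isolated)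
Conditions: MsCl (1.2 equiv), Et3N (1.5 equiv), CH2Cl2, 0 °C; then DBU (2 equiv), 0 °C → rt
Reagents that add atoms: methanesulfonyl chloride, CS(=O)(=O)Cl (its atoms are present only in the unisolated 9 and leave again as methanesulfonate)
Why: O-Mesylation followed by base-mediated E1cB-type β-elimination removes the ester-acidified C2–H and expels mesylate from C3, which should give the conjugated, sterically preferred E-enoate, whose geometry is immaterial because the double bond is saturated in step 5.

Step 5
Reactants: 10 benzyl (E)-icos-2-enoate
Product: 11 benzyl icosanoate (target)
Conditions: Cu(OAc)2·H2O (2 mol %), 1,2-(Ph2P)2C6H4 (2 mol %), (EtO)2MeSiH (2 equiv), t-BuOH (2 equiv), PhMe, rt; aq NaHCO3, silica plug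
Reagents that add atoms: none
Why: In this copper hydride-catalysed conjugate reduction (1,4-hydrosilylation type) the bisphosphine-ligated Cu–H delivers hydride to C3, t-BuOH protonates the copper enolate at C2 and the silane regenerates Cu–H, a soft hydride cycle that attacks neither an isolated ester carbonyl nor the benzylic C–O bond that heterogeneous hydrogenation would cleave.

Compound list
1 | stearic acid (octadecanoic acid) | CCCCCCCCCCCCCCCCCC(=O)O | starting material
2 | 1,1'-carbonyldiimidazole | O=C(n1ccnc1)n1ccnc1 | starting material
3 | 1-stearoylimidazole (1-(1H-imidazol-1-yl)octadecan-1-one) | CCCCCCCCCCCCCCCCCC(=O)n1ccnc1 | intermediate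
4 | monobenzyl malonate (3-(benzyloxy)-3-oxopropanoic acid) | OC(=O)CC(=O)OCc1ccccc1 | starting material
5 | magnesium enolate-carboxylate chelate of monobenzyl malonate (formed in the flask, not isolated) | [Mg+2].[O-]C(=O)C=C([O-])OCc1ccccc1 | intermediate
6 | 2-[(benzyloxy)carbonyl]-3-oxoicosanoic acid, present as its magnesium carboxylate (C2 racemic and labile, not isolated) | CCCCCCCCCCCCCCCCCC(=O)C(C(=O)O)C(=O)OCc1ccccc1 | intermediate
7 | benzyl 3-oxoicosanoate | CCCCCCCCCCCCCCCCCC(=O)CC(=O)OCc1ccccc1 | intermediate
8 | benzyl (±)-3-hydroxyicosanoate (racemic at C3) | CCCCCCCCCCCCCCCCCC(O)CC(=O)OCc1ccccc1 | intermediate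
9 | benzyl (±)-3-(methylsulfonyloxy)icosanoate (racemic at C3, not isolated) | CCCCCCCCCCCCCCCCCC(CC(=O)OCc1ccccc1)OS(C)(=O)=O | intermediate
10 | benzyl (E)-icos-2-enoate | CCCCCCCCCCCCCCCCC/C=C/C(=O)OCc1ccccc1 | intermediate
11 | benzyl icosanoate (eicosanoic acid phenylmethyl ester, achiral) | CCCCCCCCCCCCCCCCCCCC(=O)OCc1ccccc1 | target

Total step count: 5. Longest linear sequence: 5 (1 → 3 → 7 → 8 → 10 → 11).

Steps most likely to fail

**Step 2.** Three things may go wrong:
- incomplete enolisation if the magnesium chloride is not rigorously dry;
- loss of CO2 from the half-ester before it is acylated;
- hydrolysis or sluggish acyl transfer of the waxy, poorly soluble acyl donor.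

The fallback keeps the C2–C3 disconnection but replaces the metal enolate with a cyclic malonate that needs no magnesium. It sets out from 1. Stearic acid is coupled with Meldrum's acid (EDC·HCl, DMAP, CH2Cl2, 0 °C → rt) to give 5-(1-hydroxyoctadecylidene)-2,2-dimethyl-1,3-dioxane-4,6-dione F1. Heating this with benzyl alcohol in toluene brings about alcoholysis and decarboxylation. The fallback returns to the route at 7.

**Step 4.** The base may move the new double bond out of conjugation towards C3=C4, leaving material that copper hydride cannot reduce. Elimination may also stop short. The fallback gives up the alkene altogether and removes the oxygen by a radical path. It sets out from 8. The alcohol is treated with 1,1'-thiocarbonyldiimidazole (DMAP cat., 1,2-dichloroethane, 60 °C) to give benzyl 3-[(1H-imidazole-1-carbothioyl)oxy]icosanoate F2. This undergoes Barton–McCombie deoxygenation (Bu3SnH, AIBN, toluene, 90 °C). The fallback returns at 11 and bypasses 10 and step 5.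

**Step 5.** The catalytic cycle may stall through decay of the copper hydride. That would leave incomplete conversion and a mixture of two esters of almost identical polarity that is hard to separate. The fallback abandons chemoselectivity and reinstalls the ester. It sets out from 10, or from any mixture of 10 and 11. Hydrogenation over Pd/C (H2, EtOAc/THF, rt) saturates C2=C3 and hydrogenolyses the benzyl ester, and all the material converges on crystalline icosanoic acid F3, which is purified by recrystallisation. Carboxylate O-alkylation with benzyl bromide (K2CO3, DMF, rt) returns to the route at 11.

Further compounds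
F1 | step 2 | 5-(1-hydroxyoctadecylidene)-2,2-dimethyl-1,3-dioxane-4,6-dione | CCCCCCCCCCCCCCCCCC(O)=C1C(=O)OC(C)(C)OC1=O
F2 | step 4 | benzyl 3-[(1H-imidazole-1-carbothioyl)oxy]icosanoate (racemic at C3) | CCCCCCCCCCCCCCCCCC(CC(=O)OCc1ccccc1)OC(=S)n1ccnc1
F3 | step 5 | icosanoic acid | CCCCCCCCCCCCCCCCCCCC(=O)O
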